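**Retrosynthetic overview**
1. Target 18 is (3S,6R)-3-bromo-6-[(1R,3R,4R)-3-bromo-4-chloro-4-methylcyclohexyl]-2,2,6-trimethyloxane. C-3'–Br and C-4'–Cl are trans-diequatorial, which a direct trans-diaxial BrCl addition to the cyclohexene should not deliver. They are therefore traced back to the trans-diaxial bromohydrin 15 (Br on C-4', OH on C-3'; 1,2-bromine shift through a bromonium ion), then to epoxide 14, alkene 13 and enone 9.
2. Enabling feature: in the carbocycle, C-3' (CHBr) between C-2' (CH2) and C-4' (CMeCl) is a masked ethyl ketone with its two α-carbons, a 1,3-dinucleophile. C-1' (the CH that carries the oxane), C-6' and C-5' are the β-, α- and carbonyl carbons of an enal, a 1,3-dielectrophile. Enone 9 therefore comes from enal 5 and tert-butyl 3-oxopentanoate 6 by a catalytic asymmetric [3+3] Michael/aldol condensation that makes C-1'–C-2' and C-4'–C-5'.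
3. Enal 5 ⇒ aldehyde 3 (Wittig) ⇒ vinyl oxane 2 (ozonolysis) ⇒ (R)-linalool 1 (bromoetherification).
4. Ring order: oxane first (it holds both of its stereocentres and masks the tertiary alcohol and trisubstituted alkene of linalool), cyclohexane second (key step), ring halogens last.

Key step: step 4

Remark: (R)-(−)-linalool of high enantiomeric purity is taken as the commercial starting material; primed locants C-1' to C-6' denote the carbocycle atoms of the target throughout (C-1' carries the oxane, C-3' the bromine, C-4' chlorine and methyl), whatever the systematic numbering of an intermediate.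

**Route**

Step 1
Reactants: 1 (R)-linalool
Product: 2 (3S,6R)-3-bromo-6-ethenyl-2,2,6-trimethyloxane
Conditions: TBCO (1.1 equiv), MeNO2, 0 °C to rt
Reagents that add atoms: 2,4,4,6-tetrabromocyclohexa-2,5-dien-1-one (TBCO), O=C1C(Br)=CC(Br)(Br)C=C1Br
Why: Bromoetherification: TBCO transfers Br+ to the electron-rich trisubstituted alkene (the vinyl group is much less nucleophilic) and the tertiary hydroxyl opens the bromonium ion at its tertiary carbon (Markovnikov, 6-endo, favoured in polar nitromethane), C-3 being set by anti addition through a chair with bromine equatorial; because methyl and vinyl at C-6 are of similar size, the C-3 epimer and some 5-exo oxolane are expected as well, 2 is isolated by chromatography and the other bromo ethers can be returned to 1 with Zn/AcOH.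

Step 2
Reactants: 2 (3S,6R)-3-bromo-6-ethenyl-2,2,6-trimethyloxane
Product: 3 (2R,5S)-5-bromo-2,6,6-trimethyloxane-2-carbaldehyde
Conditions: O3, CH2Cl2, −78 °C; then Me2S, −78 °C to rt
Reagents that add atoms: ozone, [O-][O+]=O
Why: Ozonolysis with reductive work-up cleaves the only remaining C=C bond to the aldehyde, whose α-carbon is quaternary and therefore cannot epimerise.

Step 3
Reactants: 3 (2R,5S)-5-bromo-2,6,6-trimethyloxane-2-carbaldehyde; 4 (triphenylphosphoranylidene)acetaldehyde
Product: 5 (2E)-3-[(2R,5S)-5-bromo-2,6,6-trimethyloxan-2-yl]prop-2-enal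
Conditions: toluene, 90 °C
Reagents that add atoms: (triphenylphosphoranylidene)acetaldehyde (4), O=CC=P(c1ccccc1)(c1ccccc1)c1ccccc1
Why: Wittig olefination with the stabilised formyl ylide should give the (E)-enal, and the non-enolisable aldehyde leaves both oxane stereocentres untouched.

Step 4
Reactants: 5 (2E)-3-[(2R,5S)-5-bromo-2,6,6-trimethyloxan-2-yl]prop-2-enal; 6 tert-butyl 3-oxopentanoate
Product: 9 (5R)-5-[(2R,5S)-5-bromo-2,6,6-trimethyloxan-2-yl]-2-methylcyclohex-2-en-1-one, via Michael adduct 7 (not isolated), via cyclised keto ester 8 (not isolated)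
Conditions: (S)-2-[diphenyl(trimethylsilyloxy)methyl]pyrrolidine (20 mol%), PhCO2H (20 mol%), toluene, rt; then p-TsOH·H2O (20 mol%), toluene, 70 °C
Reagents that add atoms: tert-butyl 3-oxopentanoate (6), CCC(=O)CC(=O)OC(C)(C)C
Why: The (S)-prolinol silyl ether turns 5 into an (E)-iminium ion and C-2 of keto ester 6 adds to its β-carbon from the Si face, anti to the CPh2OSiMe3 group, which makes C-1'–C-2' and sets C-1' as R under catalyst control (the neighbouring oxane centre is expected to be a spectator). On acid treatment the ethyl ketone enolises toward C-4' and attacks the aldehyde carbon C-5' (6-(enolexo)-exo-trig aldol, makes C-4'–C-5'), water is lost to give the conjugated enone, and the tert-butyl ester is cleaved and decarboxylated, which erases the epimeric centre at C-2'. The closest known reaction type is the diarylprolinol silyl ether catalysed Michael addition of β-keto esters to enals followed by acid-mediated aldol condensation and decarboxylation to 5-substituted cyclohex-2-enones, a Robinson-type [3+3] annulation. The step needs 1,4- rather than 1,2-addition, secured by iminium activation and by the doubly activated C–H of 6 being the only nucleophile in the first stage, and a single aldol mode, secured because only C-4' to C-5' closure gives a six-membered ring (the alternatives would be four-membered). Because the β-carbon carries a fully substituted carbon, rate rather than selectivity is the concern, which is why the less hindered diphenyl catalyst and an acid co-catalyst are chosen.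

Step 5
Reactants: 9 (5R)-5-[(2R,5S)-5-bromo-2,6,6-trimethyloxan-2-yl]-2-methylcyclohex-2-en-1-one; 10 4-methylbenzenesulfonohydrazide
Product: 11 N'-[(5R)-5-[(2R,5S)-5-bromo-2,6,6-trimethyloxan-2-yl]-2-methylcyclohex-2-en-1-ylidene]-4-methylbenzenesulfonohydrazide
Conditions: TsNHNH2 (1.1 equiv), EtOH, rt
Reagents that add atoms: 4-methylbenzenesulfonohydrazide (10), Cc1ccc(cc1)S(=O)(=O)NN
Why: Condensation of the ketone with tosylhydrazide gives the α,β-unsaturated tosylhydrazone (its C=N geometry is irrelevant) without touching any stereocentre.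

Step 6
Reactants: 11 N'-[(5R)-5-[(2R,5S)-5-bromo-2,6,6-trimethyloxan-2-yl]-2-methylcyclohex-2-en-1-ylidene]-4-methylbenzenesulfonohydrazide
Product: 13 (3S,6R)-3-bromo-2,2,6-trimethyl-6-[(1R)-4-methylcyclohex-3-en-1-yl]oxane, via allylic diazene 12 (not isolated)
Conditions: catecholborane (2 equiv), CHCl3, 0 °C; then NaOAc·3H2O, reflux
Reagents that add atoms: none
Why: Reductive 1,3-transposition of an α,β-unsaturated tosylhydrazone: catecholborane adds hydride to C=N, acetate-induced loss of sulfinate gives allylic diazene 12, and its retro-ene loss of N2 delivers hydrogen to C-5' and moves the double bond to C-3'=C-4' (the carvone-to-limonene pattern), C-1' being untouched.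

Step 7
Reactants: 13 (3S,6R)-3-bromo-2,2,6-trimethyl-6-[(1R)-4-methylcyclohex-3-en-1-yl]oxane
Product: 14 (3S,6R)-3-bromo-2,2,6-trimethyl-6-[(1S,3R,6R)-6-methyl-7-oxabicyclo[4.1.0]heptan-3-yl]oxane (epoxide oxygen trans to the oxanyl group)
Conditions: 1,2:4,5-di-O-isopropylidene-β-L-erythro-2,3-hexodiulo-2,6-pyranose (L-fructose-derived Shi ketone, 30 mol%), Oxone (2KHSO5·KHSO4·K2SO4), K2CO3, Bu4NHSO4, MeCN/CH2(OMe)2/aq. Na2B4O7 buffer, 0 °C
Reagents that add atoms: potassium peroxymonosulfate (KHSO5, active oxidant of Oxone), [K+].[O-]S(=O)(=O)OO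
Why: Shi asymmetric epoxidation: the dioxirane formed from the L-fructose-derived ketone should, through the spiro transition state, deliver oxygen to the face of the trisubstituted alkene anti to the oxanyl group (catalyst control, since the remote C-1' substituent gives no bias of its own), setting C-3' and C-4' as in cis-limonene oxide (methyl cis to the C-1' substituent); the D-fructose-derived ketone is predicted to attack the other face.

Step 8
Reactants: 14 (3S,6R)-3-bromo-2,2,6-trimethyl-6-[(1S,3R,6R)-6-methyl-7-oxabicyclo[4.1.0]heptan-3-yl]oxane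
Product: 15 (1S,2S,5R)-2-bromo-5-[(2R,5S)-5-bromo-2,6,6-trimethyloxan-2-yl]-2-methylcyclohexan-1-ol
Conditions: HBr (33% in AcOH, 1.05 equiv), CH2Cl2, −78 °C
Reagents that add atoms: hydrogen bromide, Br
Why: Acidic epoxide opening by bromide at the tertiary carbon C-4' with inversion is at once Markovnikov and trans-diaxial (Fürst–Plattner) for this epoxide, as in the acid opening of cis-limonene oxide at C-1, so bromine enters C-4' cis to the oxanyl group and the C-3' hydroxyl stays axial and antiperiplanar to it.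

Step 9
Reactants: 15 (1S,2S,5R)-2-bromo-5-[(2R,5S)-5-bromo-2,6,6-trimethyloxan-2-yl]-2-methylcyclohexan-1-ol
Product: 18 deoxycaespitol (3S,6R)-3-bromo-6-[(1R,3R,4R)-3-bromo-4-chloro-4-methylcyclohexyl]-2,2,6-trimethyloxane, via chlorosulfite 16 (not isolated), via bromonium chloride 17 (not isolated)
Conditions: SOCl2 (1.5 equiv), pyridine (2 equiv), CH2Cl2, −20 °C to rt
Reagents that add atoms: thionyl chloride, ClS(Cl)=O
Why: Deoxychlorination with neighbouring-group participation by bromine: the axial chlorosulfite 16 is expelled by the antiperiplanar C-4' bromine to give bromonium ion 17 on the ring face cis to the oxanyl group, and chloride opens it at the tertiary carbon C-4' from the opposite face (Markovnikov), so that bromine ends on C-3' and chlorine on C-4', trans to each other and both equatorial, each centre having been inverted once.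

**Compound list**
1 | (R)-linalool, (3R)-3,7-dimethylocta-1,6-dien-3-ol | O[C@@](C)(C=C)CCC=C(C)C | starting material
2 | (3S,6R)-3-bromo-6-ethenyl-2,2,6-trimethyloxane (Br trans to vinyl) | CC1(C)O[C@@](C)(C=C)CC[C@@H]1Br | intermediate
3 | (2R,5S)-5-bromo-2,6,6-trimethyloxane-2-carbaldehyde | CC1(C)O[C@@](C)(C=O)CC[C@@H]1Br | intermediate
4 | (triphenylphosphoranylidene)acetaldehyde | O=CC=P(c1ccccc1)(c1ccccc1)c1ccccc1 | starting material
5 | (2E)-3-[(2R,5S)-5-bromo-2,6,6-trimethyloxan-2-yl]prop-2-enal | CC1(C)O[C@@](C)(/C=C/C=O)CC[C@@H]1Br | intermediate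
6 | tert-butyl 3-oxopentanoate | CCC(=O)CC(=O)OC(C)(C)C | starting material
7 | tert-butyl 2-[(1R)-1-[(2R,5S)-5-bromo-2,6,6-trimethyloxan-2-yl]-3-oxopropyl]-3-oxopentanoate (C-2 epimers) | CC1(C)O[C@@](C)([C@H](CC=O)C(C(=O)CC)C(=O)OC(C)(C)C)CC[C@@H]1Br | intermediate
8 | tert-butyl (6R)-6-[(2R,5S)-5-bromo-2,6,6-trimethyloxan-2-yl]-3-methyl-2-oxocyclohex-3-ene-1-carboxylate (C-1 epimers) | CC1(C)O[C@@](C)([C@@H]2CC=C(C)C(=O)C2C(=O)OC(C)(C)C)CC[C@@H]1Br | intermediate
9 | (5R)-5-[(2R,5S)-5-bromo-2,6,6-trimethyloxan-2-yl]-2-methylcyclohex-2-en-1-one | CC1(C)O[C@@](C)([C@@H]2CC=C(C)C(=O)C2)CC[C@@H]1Br | intermediate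
10 | 4-methylbenzenesulfonohydrazide | Cc1ccc(cc1)S(=O)(=O)NN | starting material
11 | N'-[(5R)-5-[(2R,5S)-5-bromo-2,6,6-trimethyloxan-2-yl]-2-methylcyclohex-2-en-1-ylidene]-4-methylbenzenesulfonohydrazide | CC1(C)O[C@@](C)([C@@H]2CC=C(C)C(=NNS(=O)(=O)c3ccc(C)cc3)C2)CC[C@@H]1Br | intermediate
12 | [(5R)-5-[(2R,5S)-5-bromo-2,6,6-trimethyloxan-2-yl]-2-methylcyclohex-2-en-1-yl]diazene (C-1 epimers) | CC1(C)O[C@@](C)([C@@H]2CC=C(C)C(N=N)C2)CC[C@@H]1Br | intermediate
13 | (3S,6R)-3-bromo-2,2,6-trimethyl-6-[(1R)-4-methylcyclohex-3-en-1-yl]oxane | CC1(C)O[C@@](C)([C@@H]2CCC(C)=CC2)CC[C@@H]1Br | intermediate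
14 | (3S,6R)-3-bromo-2,2,6-trimethyl-6-[(1S,3R,6R)-6-methyl-7-oxabicyclo[4.1.0]heptan-3-yl]oxane | CC1(C)O[C@@](C)([C@@H]2CC[C@@]3(C)O[C@H]3C2)CC[C@@H]1Br | intermediate
15 | (1S,2S,5R)-2-bromo-5-[(2R,5S)-5-bromo-2,6,6-trimethyloxan-2-yl]-2-methylcyclohexan-1-ol | CC1(C)O[C@@](C)([C@@H]2CC[C@](C)(Br)[C@@H](O)C2)CC[C@@H]1Br | intermediate
16 | (1S,2S,5R)-2-bromo-5-[(2R,5S)-5-bromo-2,6,6-trimethyloxan-2-yl]-2-methylcyclohexyl chlorosulfite | CC1(C)O[C@@](C)([C@@H]2CC[C@](C)(Br)[C@@H](OS(Cl)=O)C2)CC[C@@H]1Br | intermediate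
17 | bromonium ion bridging C-3' and C-4' on the face cis to the oxanyl group, chloride counter-ion | CC1(C)O[C@@](C)([C@@H]2CC[C@]3(C)[Br+][C@@H]3C2)CC[C@@H]1Br.[Cl-] | intermediate
18 | deoxycaespitol, (3S,6R)-3-bromo-6-[(1R,3R,4R)-3-bromo-4-chloro-4-methylcyclohexyl]-2,2,6-trimethyloxane | CC1(C)O[C@@](C)([C@@H]2CC[C@@](C)(Cl)[C@H](Br)C2)CC[C@@H]1Br | target

**Step count and risks**

Total step count: 9. Longest linear sequence: 9 steps (1 to 18).

Steps most likely to fail:

1. Step 4. The conjugate addition may stall because the β-carbon of the iminium ion is flanked by a fully substituted carbon; the resident oxane centre may erode the catalyst's facial control; and the acid stage may open the di-tertiary oxane. The fallback sets out from 3 and comes back at 9. Horner–Wadsworth–Emmons olefination of 3 with dimethyl (2-oxobutyl)phosphonate (LiCl, iPr2NEt, MeCN) would give (1E)-1-[(2R,5S)-5-bromo-2,6,6-trimethyloxan-2-yl]pent-1-en-3-one F1. Hosomi–Sakurai conjugate allylation (allyltrimethylsilane, TiCl4, CH2Cl2, −78 °C), a small nucleophile that tolerates a hindered β-carbon, would give the allyl ketone (5R)-5-[(2R,5S)-5-bromo-2,6,6-trimethyloxan-2-yl]oct-7-en-3-one F2, with C-1' set by substrate control from the oxane centre and any epimer removed by chromatography. Ozonolysis (O3, CH2Cl2, −78 °C; then Me2S) would give the keto aldehyde (3R)-3-[(2R,5S)-5-bromo-2,6,6-trimethyloxan-2-yl]-5-oxoheptanal F3. Its aldol condensation (piperidine, AcOH, toluene, 80 °C) closes C-4'–C-5' and gives 9.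

2. Step 9. Chloride may collapse on the secondary carbon of the bromonium ion, which would leave a tertiary bromide and a secondary chloride, because attack at C-4' has to pass through a twist-boat; the ion may also lose a proton. The fallback sets out from 9 and arrives at 18. Corey–Bakshi–Shibata reduction of 9 with (R)-2-methyl-CBS-oxazaborolidine and BH3·SMe2 (catalyst-controlled equatorial hydride delivery) would give the trans allylic alcohol (1S,5R)-5-[(2R,5S)-5-bromo-2,6,6-trimethyloxan-2-yl]-2-methylcyclohex-2-en-1-ol F4. Appel bromination (CBr4, PPh3, CH2Cl2, 0 °C) with inversion would give the allylic bromide (3S,6R)-3-bromo-6-[(1R,5R)-5-bromo-4-methylcyclohex-3-en-1-yl]-2,2,6-trimethyloxane F5, with bromine on C-3' cis to the oxanyl group. Addition of HCl (CH2Cl2, −78 °C) would then protonate C-5', so that the cation is born on C-4', is bridged by the neighbouring bromine and is captured there by chloride anti to bromine, giving 18.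

3. Step 1. Competing 5-exo closure and the missing facial bias (methyl against vinyl at C-6) may leave little of 2. The fallback sets out from 1 and comes back at 9; it uses the bromo ether only as a mask for the hydroxy-alkene and sets the bromine-bearing oxane centre late. The C-3 epimer (3R,6R)-3-bromo-6-ethenyl-2,2,6-trimethyloxane F6 from step 1 is taken through steps 2 to 4 unchanged. This passes through the aldehyde (2R,5R)-5-bromo-2,6,6-trimethyloxane-2-carbaldehyde F7, the enal (2E)-3-[(2R,5R)-5-bromo-2,6,6-trimethyloxan-2-yl]prop-2-enal F8, the Michael adduct tert-butyl 2-[(1R)-1-[(2R,5R)-5-bromo-2,6,6-trimethyloxan-2-yl]-3-oxopropyl]-3-oxopentanoate F9 and the keto ester tert-butyl (6R)-6-[(2R,5R)-5-bromo-2,6,6-trimethyloxan-2-yl]-3-methyl-2-oxocyclohex-3-ene-1-carboxylate F10, and ends at the enone (5R)-5-[(2R,5R)-5-bromo-2,6,6-trimethyloxan-2-yl]-2-methylcyclohex-2-en-1-one F11. Zinc-mediated reductive elimination of the β-bromo ether (activated Zn, NH4Cl, EtOH, reflux) would open the oxane to the hydroxy dienone (5R)-5-[(2R)-2-hydroxy-6-methylhept-5-en-2-yl]-2-methylcyclohex-2-en-1-one F12. A second bromoetherification (TBCO, MeNO2, 0 °C), now with the cyclohexenonyl group equatorial in the chair-like transition state, should close the oxane with bromine trans to the ring and give 9.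

**Further compounds**
F1 | step 4 | (1E)-1-[(2R,5S)-5-bromo-2,6,6-trimethyloxan-2-yl]pent-1-en-3-one | CC1(C)O[C@@](C)(/C=C/C(=O)CC)CC[C@@H]1Br
F2 | step 4 | (5R)-5-[(2R,5S)-5-bromo-2,6,6-trimethyloxan-2-yl]oct-7-en-3-one | CC1(C)O[C@@](C)([C@@H](CC(=O)CC)CC=C)CC[C@@H]1Br
F3 | step 4 | (3R)-3-[(2R,5S)-5-bromo-2,6,6-trimethyloxan-2-yl]-5-oxoheptanal | CC1(C)O[C@@](C)([C@@H](CC(=O)CC)CC=O)CC[C@@H]1Br
F4 | step 9 | (1S,5R)-5-[(2R,5S)-5-bromo-2,6,6-trimethyloxan-2-yl]-2-methylcyclohex-2-en-1-ol | CC1(C)O[C@@](C)([C@@H]2CC=C(C)[C@@H](O)C2)CC[C@@H]1Br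
F5 | step 9 | (3S,6R)-3-bromo-6-[(1R,5R)-5-bromo-4-methylcyclohex-3-en-1-yl]-2,2,6-trimethyloxane | CC1(C)O[C@@](C)([C@@H]2CC=C(C)[C@H](Br)C2)CC[C@@H]1Br
F6 | step 1 | (3R,6R)-3-bromo-6-ethenyl-2,2,6-trimethyloxane | CC1(C)O[C@@](C)(C=C)CC[C@H]1Br
F7 | step 1 | (2R,5R)-5-bromo-2,6,6-trimethyloxane-2-carbaldehyde | CC1(C)O[C@@](C)(C=O)CC[C@H]1Br
F8 | step 1 | (2E)-3-[(2R,5R)-5-bromo-2,6,6-trimethyloxan-2-yl]prop-2-enal | CC1(C)O[C@@](C)(/C=C/C=O)CC[C@H]1Br
F9 | step 1 | tert-butyl 2-[(1R)-1-[(2R,5R)-5-bromo-2,6,6-trimethyloxan-2-yl]-3-oxopropyl]-3-oxopentanoate | CC1(C)O[C@@](C)([C@H](CC=O)C(C(=O)CC)C(=O)OC(C)(C)C)CC[C@H]1Br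
F10 | step 1 | tert-butyl (6R)-6-[(2R,5R)-5-bromo-2,6,6-trimethyloxan-2-yl]-3-methyl-2-oxocyclohex-3-ene-1-carboxylate | CC1(C)O[C@@](C)([C@@H]2CC=C(C)C(=O)C2C(=O)OC(C)(C)C)CC[C@H]1Br
F11 | step 1 | (5R)-5-[(2R,5R)-5-bromo-2,6,6-trimethyloxan-2-yl]-2-methylcyclohex-2-en-1-one | CC1(C)O[C@@](C)([C@@H]2CC=C(C)C(=O)C2)CC[C@H]1Br
F12 | step 1 | (5R)-5-[(2R)-2-hydroxy-6-methylhept-5-en-2-yl]-2-methylcyclohex-2-en-1-one | O[C@@](C)([C@@H]1CC=C(C)C(=O)C1)CCC=C(C)C
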